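**Remark on the chemistry (assumption):** 1-(2,6-dihydroxy-4-methoxyphenyl)ethanone (1) is taken as a catalogue compound, which spares a selective mono-O-methylation. The 5-hydroxyl of the chromone is left free on purpose, because it anchors the silicon activator in the key step.

## Structural features

The target 16 is an achiral flavone in which benzene ring A is fused to the 4-pyranone ring C. Ring B (2,4-dihydroxyphenyl) is attached through C1' to C2, a 3-methylbut-2-enyl (prenyl) chain sits on C3, a hydroxyl on C5 is hydrogen-bonded to the C4 carbonyl, and C7 carries a methoxy group. There is no stereocentre, so the problem is one of regiochemistry and functional-group tolerance. The fragile parts are the trisubstituted prenyl olefin, the electron-rich ring B, and above all the pairing of the free 2'-OH with the C3 prenyl group, which cyclises under acid or oxidising conditions. The real difficulty lies in the tetrasubstituted C2=C3 bond of ring C: aryl and prenyl must be placed on adjacent carbons without ambiguity (C- versus O-prenylation, linear versus branched prenyl, C3 versus C6 or C8), and four oxygens must end as one methyl ether and three free phenols. The key step uses the polarity already present in the skeleton: C2 is the β-carbon of the vinylogous ester O1–C2=C3–C4=O and becomes a strong electrophile once the carbonyl oxygen carries silicon, whereas C1' of ring B is para to one oxygen and ortho to the other in a resorcinol ether and is therefore its most nucleophilic C–H. The C5 hydroxyl, peri to the carbonyl, lets a difunctional silicon reagent bridge O5 and O4, so no separate protecting group is needed there.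

## Logic of the disconnections

**16 to 15.** The two O–allyl bonds on ring B are cut. The ring B phenols must stay masked through the electrophilic and oxidising key step and be freed last, under neutral and non-oxidising conditions, because a free 2'-OH next to the prenyl group tolerates neither acid nor oxidant. The skeleton is not simplified, but the sensitive pairing is kept out of every earlier step. The forward step needs allyl transfer from Pd(PPh3)4 (zerovalent palladium) to an amine that leaves the prenyl group, the pyranone and the chelated 5-OH alone.

**15 to 8 and 11.** The C2–C1' bond is cut. Both carbons have the right innate polarity, so neither fragment needs a halogen or a metal, and the prenyl group is already on C3, so ring C poses no regiochemical question. The target falls into two halves of similar size, each one to three steps from commodity chemicals. The forward step must activate 8 to 12, have 11 attack through its C4 to give 13, remove hydride to reach 14 and strip silicon, all in one flask and with the acid buffered.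

**8 to 5.** The O1–C2 and C2–C3 bonds are cut, C2 being a one-carbon unit from a formamide acetal; 6 and 7 lie on the way. This is the standard assembly of a 3-substituted chromone from an ortho-hydroxyaryl ketone and removes ring C completely. The forward step must condense at a hindered methylene, close through the single free phenol, and take the MOM group off 7 in an acid stage mild enough to spare the olefin.

**5 to 2 and 3.** The bond between the ketone α-carbon and the allylic CH2 is cut; 4 lies on the way. Alkylation at sp3 carbon fixes the prenyl group on the future C3, and SN2 attack on the primary bromide gives the linear isomer. The forward step must alkylate the dianion at carbon, and only once.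

**2 to 1.** The O–CH2 bond of the MOM ether is cut. Masking one of the two equivalent phenols lets step 2 run through a dianion and not a trianion, and leaves exactly one phenol for ring closure; the group is lost in the acid stage of step 3, so it costs one step in all. The forward step must stop at the mono-ether, which the hydrogen bond of the remaining hydroxyl should ensure.

**11 to 9 and 10.** Both O–allyl bonds are cut, leading back to two bulk chemicals, with 10 used twice. The only demand is O- over C-allylation at both phenols.

## Other disconnections considered

**Alternative 1:** The cut runs through O1–C8a and C4–C4a, so ring C is annulated onto a benzene ring that carries neither bond. CsF releases an aryne from silyl triflate A2 (5-methoxy-3-(methoxymethoxy)-2-(trimethylsilyl)phenyl triflate). The enolate oxygen of keto ester A1 (methyl 3-[2,4-bis(methoxymethoxy)phenyl]-2-(3-methylbut-2-enyl)-3-oxopropanoate) adds to the aryne carbon remote from the MOM ether. The aryl anion next to that ether then attacks the ester and gives A3 (2-[2,4-bis(methoxymethoxy)phenyl]-7-methoxy-5-(methoxymethoxy)-3-(3-methylbut-2-enyl)chromen-4-one). Acid would then remove three MOM groups to reach 16.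
- In favour: two bonds and ring C form in one operation, the alkoxy group polarises the aryne and so sets the 5,7-pattern, and no oxidant is needed. The prenyl group is introduced by alkylating a β-keto ester, which is more controlled than the methyl ketone alkylation of step 2; on that point the alternative is the better.
- Against: β-keto ester enolates normally attack arynes through carbon (α-arylation or insertion into the C–C bond), whereas this path needs attack through oxygen. The aryne can also undergo an ene reaction with the trisubstituted olefin. A2 would take about four steps from a phenol. The end game exposes the free 2'-OH and the prenyl group to acid, the conditions under which they cyclise.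
- Comparison: on structure the alternative is more ambitious (a ring and two bonds against one bond) and equally convergent. On mechanism both plans rest on a selectivity that precedent does not secure, so they are equals in risk at the key step, but the chosen plan has the safer deprotection. On step economy the alternative is longer, about ten steps against six.

**Alternative 2:** The cut is the C4a–C5 bond and with it the whole of ring A, which is built last. Pyranone A4 (methyl 4-[6-[2,4-bis(methoxymethoxy)phenyl]-5-(3-methylbut-2-enyl)-4-oxopyran-2-yl]-3-oxobutanoate) carries a 3-oxobutanoate chain on the carbon that becomes C8a. With Mg(OMe)2 in methanol the pyranone carbon that becomes C4a attacks the terminal ester (Claisen condensation), and enolisation aromatises ring A to the diol A5 (2-[2,4-bis(methoxymethoxy)phenyl]-5,7-dihydroxy-3-(3-methylbut-2-enyl)chromen-4-one). Methylation of the 7-OH and acid removal of the MOM groups would follow.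
- In favour: the chain dictates the oxygenation pattern of ring A and magnesium chelation templates the closure. Claisen aromatisations of pyranone-masked polyketides are a known reaction class, so the key step has closer precedent than step 5; there the alternative is the better. The 7-OH of A5 is far more acidic than the chelated 5-OH, so the methylation is secure.
- Against: ring A is bought ready-made in the chosen plan, and here it is traded for a polycarbonyl compound whose assembly would take many steps. That assembly must also avoid pyranone opening by methoxide and condensation through the side-chain methylene. Two steps follow the key step, and the acid deprotection problem remains.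
- Comparison: on structure it builds what can be bought; on mechanism its key step is the sounder; on step economy it is much poorer, well over ten steps.

**Alternative 3:** The cut runs through C3–C4 and O1–C2. Ring C is made from the symmetric aldehyde A6 (2,6-dihydroxy-4-methoxybenzaldehyde) and the enyne A7 (2,4-bis(methoxymethoxy)-1-(5-methylhex-4-en-1-ynyl)benzene). [Cp*RhCl2]2 (trivalent rhodium) with Cu(OAc)2 as oxidant cleaves the aldehyde C–H bond under direction by the ortho phenoxide. The alkyne inserts into the acyl–rhodium bond with the aryl-bearing carbon on the metal, and C–O reductive elimination closes the pyranone to give A8 (2-[2,4-bis(methoxymethoxy)phenyl]-5-hydroxy-7-methoxy-3-(3-methylbut-2-enyl)chromen-4-one).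
- In favour: it is the most convergent plan, giving ring C and both its substituents in one step. Oxidative annulation of salicylaldehydes with internal alkynes is a known reaction class, so precedent is better than for step 5. The symmetry of A6 removes any question of which hydroxyl closes the ring. At about five or six steps it is the equal of the chosen plan or slightly better.
- Against: the CH2 of A7 is both propargylic and allylic and invites isomerisation to an allene or a conjugated enyne under hot acetate conditions. The olefin can bind or insert at rhodium. Stoichiometric divalent copper at high temperature is a poor match for an electron-rich free diphenol. Making A7 reopens the linear-versus-branched question for the prenyl unit, which the chosen plan settles by a simple SN2 alkylation. The MOM ethers again call for acid at the end, although allyl ethers could replace them, so this point is not intrinsic.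
- Comparison: on structure it is the better; on mechanism it is a known class with several substrate-specific hazards, set against an unprecedented but electronically well-matched step; on step economy it is equal or better.

Key step: step 5

## Route

**Step 1**
Reactants: 1 1-(2,6-dihydroxy-4-methoxyphenyl)ethanone
Product: 2 1-[2-hydroxy-4-methoxy-6-(methoxymethoxy)phenyl]ethanone
Conditions: MOMCl (1.1 equiv), K2CO3 (1.5 equiv), acetone, 0 °C to rt
Reagents that add atoms: chloromethyl methyl ether, COCCl
Why: Williamson-type O-alkylation of a phenoxide; once one hydroxyl is etherified the other is held in a strong hydrogen bond to the carbonyl and is far less nucleophilic, so the reaction should stop at the mono-ether (the two hydroxyls of 1 are equivalent, so there is no regiochemical question).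

**Step 2**
Reactants: 2 1-[2-hydroxy-4-methoxy-6-(methoxymethoxy)phenyl]ethanone; 3 1-bromo-3-methylbut-2-ene (prenyl bromide)
Product: 5 1-[2-hydroxy-4-methoxy-6-(methoxymethoxy)phenyl]-5-methylhex-4-en-1-one, via dilithium phenoxide enolate 4 (not isolated)
Conditions: LiN(iPr)2 (2.2 equiv), THF, −78 to −20 °C; 3 (1.0 equiv), −78 to 0 °C; AcOH
Reagents that add atoms: none
Why: Alkylation of a phenoxide–enolate dianion of an ortho-hydroxyaryl methyl ketone: the second equivalent of amide removes a methyl proton, and the enolate carbon is the softest and most reactive site of 4. The primary allylic bromide reacts by SN2 at CH2, so the prenyl unit arrives unrearranged, and the MOM ether is inert to the base.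

**Step 3**
Reactants: 5 1-[2-hydroxy-4-methoxy-6-(methoxymethoxy)phenyl]-5-methylhex-4-en-1-one
Product: 8 5-hydroxy-7-methoxy-3-(3-methylbut-2-enyl)chromen-4-one, via enaminone 6 (not isolated), via MOM-protected chromone 7 (not isolated)
Conditions: Me2NCH(OMe)2 (3 equiv), toluene, 100 °C; concentrate; 2 M aq. HCl/MeOH, 40 °C
Reagents that add atoms: N,N-dimethylformamide dimethyl acetal, COC(OC)N(C)C
Why: Enaminone route to 3-substituted chromones: aminomethylenation of the activated methylene, conjugate addition of the ortho phenol and loss of dimethylamine build the pyranone. The acidic methanol stage completes the closure and cleaves the MOM ether peri to the carbonyl by acetal exchange, while the isolated trisubstituted olefin should be too slow to add methanol in such dilute acid.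

**Step 4**
Reactants: 9 benzene-1,3-diol (resorcinol); 10 3-bromoprop-1-ene (allyl bromide)
Product: 11 1,3-bis(allyloxy)benzene
Conditions: 10 (2.5 equiv in all), K2CO3 (3 equiv), acetone, reflux
Reagents that add atoms: 3-bromoprop-1-ene (allyl bromide, the second equivalent, for the second ether), C=CCBr
Why: Double Williamson etherification in which each phenoxide oxygen of 9 displaces bromide from one molecule of 10, so two equivalents of 10 are consumed. K2CO3 in acetone favours O- over C-allylation of the phenoxide.

**Step 5**
Reactants: 8 5-hydroxy-7-methoxy-3-(3-methylbut-2-enyl)chromen-4-one; 11 1,3-bis(allyloxy)benzene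
Product: 15 2-[2,4-bis(allyloxy)phenyl]-5-hydroxy-7-methoxy-3-(3-methylbut-2-enyl)chromen-4-one, via silylene-bridged benzopyrylium triflate 12 (not isolated), via 2H-chromene silyl enol ether 13 (not isolated), via silylene-bridged flavylium salt 14 (not isolated)
Conditions: iPr2Si(OTf)2 (1.2 equiv), 2,6-di-tert-butyl-4-methylpyridine (2.5 equiv), CH2Cl2, 0 °C; 11 (3 equiv), 0 °C to rt; DDQ (1.2 equiv), −20 to 0 °C; Et3N·3HF, then aq. NaHCO3
Reagents that add atoms: none
Why: Proposed new method: the silyl ditriflate should tie the peri 5-OH and the carbonyl oxygen into a six-membered silylene chelate and so turn 8 into benzopyrylium ion 12, whose C2 is an oxocarbenium carbon; the closest known reaction type is the capture of 4-silyloxybenzopyrylium ions, including silicon-bridged ones from 5-hydroxychromones, by silyl enol ethers, silyloxyfurans, allyl metals and indoles, and an electron-rich arene C–H bond is asked here to play the part of those nucleophiles. Arene 11 should attack C2 through its C4 in a Friedel–Crafts substitution, the hindered pyridine takes the proton, and the neutral 2H-chromene silyl enol ether 13 results. DDQ then removes hydride from C2–H, which lies next to the ring oxygen, the new aryl group and the enol ether double bond, to give the aromatic flavylium ion 14, in line with known DDQ oxidations of 2H-chromenes and of flavanone silyl enol ethers; fluoride strips the silicon bridge and returns the C4 carbonyl and the 5-OH of 15. No ring closes, and the only stereocentre formed, C2 of 13, is racemic and is erased in the same flask, so nothing has to be controlled there. On the arene, C4 and C6 are equivalent and are para to one allyloxy group and ortho to the other, whereas C2 between the two oxygens is shielded, so a single C1' regiochemistry is expected; on the electrophile only C2 is open, because C3 carries the prenyl group. The buffer keeps triflic acid away from the prenyl olefin and the allyl ethers, the threefold excess of 11 is meant to outrun the weaker π-nucleophile (the trisubstituted olefin of a second molecule), and hydride loss from C2 should beat attack on the prenyl group because only it leads to an aromatic cation.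

**Step 6**
Reactants: 15 2-[2,4-bis(allyloxy)phenyl]-5-hydroxy-7-methoxy-3-(3-methylbut-2-enyl)chromen-4-one
Product: 16 2-(2,4-dihydroxyphenyl)-5-hydroxy-7-methoxy-3-(3-methylbut-2-enyl)chromen-4-one
Conditions: Pd(PPh3)4 (5 mol %), morpholine (10 equiv), THF, rt, degassed
Reagents that add atoms: none
Why: Tsuji–Trost-type deallylation: zerovalent palladium ionises each allyl aryl ether to a π-allylpalladium phenoxide and morpholine traps the allyl fragment. The prenyl group is a carbon-bound olefin without a leaving group and is inert, and the neutral, non-oxidising medium avoids cyclisation of the freed 2'-OH onto the prenyl olefin.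

## Compound list

1 | 1-(2,6-dihydroxy-4-methoxyphenyl)ethanone | CC(=O)c1c(O)cc(OC)cc1O | starting material
2 | 1-[2-hydroxy-4-methoxy-6-(methoxymethoxy)phenyl]ethanone | CC(=O)c1c(O)cc(OC)cc1OCOC | intermediate
3 | 1-bromo-3-methylbut-2-ene (prenyl bromide) | CC(C)=CCBr | starting material
4 | dilithium phenoxide enolate of 2 (not isolated) | [Li+].[Li+].C=C([O-])c1c([O-])cc(OC)cc1OCOC | intermediate
5 | 1-[2-hydroxy-4-methoxy-6-(methoxymethoxy)phenyl]-5-methylhex-4-en-1-one | CC(C)=CCCC(=O)c1c(O)cc(OC)cc1OCOC | intermediate
6 | (E)-3-(dimethylamino)-1-[2-hydroxy-4-methoxy-6-(methoxymethoxy)phenyl]-2-(3-methylbut-2-enyl)prop-2-en-1-one (not isolated; drawn as E, either geometry cyclises) | CN(C)/C=C(\CC=C(C)C)C(=O)c1c(O)cc(OC)cc1OCOC | intermediate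
7 | 7-methoxy-5-(methoxymethoxy)-3-(3-methylbut-2-enyl)chromen-4-one (not isolated) | COCOc1cc(OC)cc2occ(CC=C(C)C)c(=O)c12 | intermediate
8 | 5-hydroxy-7-methoxy-3-(3-methylbut-2-enyl)chromen-4-one | COc1cc(O)c2c(=O)c(CC=C(C)C)coc2c1 | intermediate
9 | benzene-1,3-diol (resorcinol) | Oc1cccc(O)c1 | starting material
10 | 3-bromoprop-1-ene (allyl bromide) | C=CCBr | starting material
11 | 1,3-bis(allyloxy)benzene | C=CCOc1cccc(OCC=C)c1 | intermediate
12 | 4,5-[(diisopropylsilanediyl)bis(oxy)]-7-methoxy-3-(3-methylbut-2-enyl)chromenylium triflate, silicon bridging O4 and O5 (not isolated) | COc1cc2c3c(c1)[o+]cc(CC=C(C)C)c3O[Si](C(C)C)(C(C)C)O2.[O-]S(=O)(=O)C(F)(F)F | intermediate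
13 | 2-[2,4-bis(allyloxy)phenyl]-4,5-[(diisopropylsilanediyl)bis(oxy)]-7-methoxy-3-(3-methylbut-2-enyl)-2H-chromene, racemic at C2 (not isolated) | COc1cc2c3c(c1)OC(c1ccc(OCC=C)cc1OCC=C)C(CC=C(C)C)=C3O[Si](C(C)C)(C(C)C)O2 | intermediate
14 | 2-[2,4-bis(allyloxy)phenyl]-4,5-[(diisopropylsilanediyl)bis(oxy)]-7-methoxy-3-(3-methylbut-2-enyl)chromenylium, counter-ion the monoanion of reduced DDQ (not isolated) | COc1cc2c3c(c1)[o+]c(-c1ccc(OCC=C)cc1OCC=C)c(CC=C(C)C)c3O[Si](C(C)C)(C(C)C)O2.[O-]c1c(Cl)c(Cl)c(O)c(C#N)c1C#N | intermediate
15 | 2-[2,4-bis(allyloxy)phenyl]-5-hydroxy-7-methoxy-3-(3-methylbut-2-enyl)chromen-4-one | COc1cc(O)c2c(=O)c(CC=C(C)C)c(-c3ccc(OCC=C)cc3OCC=C)oc2c1 | intermediate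
16 | 2-(2,4-dihydroxyphenyl)-5-hydroxy-7-methoxy-3-(3-methylbut-2-enyl)chromen-4-one (CNP0288435.0) | COc1cc(O)c2c(=O)c(CC=C(C)C)c(-c3ccc(O)cc3O)oc2c1 | target

## Step count and least certain steps

Total step count: 6. Longest linear sequence: 5 (steps 1, 2, 3, 5 and 6); step 4 is the only step of the second branch.

**Step 5 (proposed new method).** The most likely failure is that addition of the arene to the donor-stabilised benzopyrylium ion is too slow. Attack by the prenyl olefin of a second molecule, acid-induced cyclisation, or simple return of the chromone on work-up would then take over. A second hazard is over-oxidation of the electron-rich arene or the prenyl group by DDQ.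
Fallback, known chemistry throughout, setting out from 5 and 11 and returning at 15: Vilsmeier–Haack formylation of 11 (POCl3, DMF) should give 2,4-bis(allyloxy)benzaldehyde F1. Pinnick oxidation (NaClO2, NaH2PO4, 2-methylbut-2-ene) gives 2,4-bis(allyloxy)benzoic acid F2, and oxalyl chloride with catalytic DMF gives 2,4-bis(allyloxy)benzoyl chloride F3. The lithium dianion of 5 (LiN(SiMe3)2, 3 equiv, THF, −78 °C) is C-acylated with F3 in a Baker–Venkataraman-type construction to give 1-[2,4-bis(allyloxy)phenyl]-3-[2-hydroxy-4-methoxy-6-(methoxymethoxy)phenyl]-2-(3-methylbut-2-enyl)propane-1,3-dione F4. Dilute HCl in methanol then cyclodehydrates F4 and removes the MOM group, which leads to 15. The C2–C1' bond is then formed by acylation and not by C–H coupling, at the cost of about three more steps.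

**Step 2.** Proton exchange between the alkylated ketone and unreacted dianion may lead to double prenylation, and some O-prenylation of the phenoxide is possible.
Fallback, setting out from 1 and 3 and returning at 8: both phenols of 1 are protected (NaH, MOMCl, DMF) to give 1-[4-methoxy-2,6-bis(methoxymethoxy)phenyl]ethanone F5. Its simple lithium enolate (LiN(iPr)2, 1.05 equiv, THF, −78 °C) is alkylated with 3 to give 1-[4-methoxy-2,6-bis(methoxymethoxy)phenyl]-5-methylhex-4-en-1-one F6. Dilute HCl in methanol frees 1-(2,6-dihydroxy-4-methoxyphenyl)-5-methylhex-4-en-1-one F7, and Me2NCH(OMe)2 at 100 °C closes this to 8. The dianion is replaced by a monoenolate of a fully protected ketone, at the price of one more step.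

**Step 3.** Condensation at the hindered α-methylene may be sluggish, the acetal may O-methylate the chelated phenol, and the acid stage may add methanol across the prenyl olefin.
Fallback, setting out from 5 and returning at 8: Claisen formylation with NaH and ethyl formate in THF should give the cyclic hemiacetal 2-hydroxy-7-methoxy-5-(methoxymethoxy)-3-(3-methylbut-2-enyl)chroman-4-one F8. Brief treatment with dilute HCl in methanol dehydrates it and removes the MOM group to give 8. The C2 carbon then comes from a formate ester through an enolate, and no hot methylating acetal is present.

**Step 6.** The π-allylpalladium intermediate may transfer allyl to a carbon of the very electron-rich ring B, or the freed 2'-OH may cyclise onto the prenyl group during work-up.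
Fallback, setting out from 15 and returning at 16: isomerisation of both allyl ethers with hydrogen-activated [Ir(cod)(PMePh2)2]PF6 in THF should give 2-[2,4-bis[(E)-prop-1-enoxy]phenyl]-5-hydroxy-7-methoxy-3-(3-methylbut-2-enyl)chromen-4-one F9. Its enol ethers are then hydrolysed with 0.1 M HCl in aqueous acetone at rt to give 16. No π-allyl species is formed at any point.

## Further compounds

F1 | step 5 | 2,4-bis(allyloxy)benzaldehyde | O=Cc1ccc(OCC=C)cc1OCC=C
F2 | step 5 | 2,4-bis(allyloxy)benzoic acid | OC(=O)c1ccc(OCC=C)cc1OCC=C
F3 | step 5 | 2,4-bis(allyloxy)benzoyl chloride | ClC(=O)c1ccc(OCC=C)cc1OCC=C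
F4 | step 5 | 1-[2,4-bis(allyloxy)phenyl]-3-[2-hydroxy-4-methoxy-6-(methoxymethoxy)phenyl]-2-(3-methylbut-2-enyl)propane-1,3-dione (racemic, enolisable) | COCOc1cc(OC)cc(O)c1C(=O)C(CC=C(C)C)C(=O)c1ccc(OCC=C)cc1OCC=C
F5 | step 2 | 1-[4-methoxy-2,6-bis(methoxymethoxy)phenyl]ethanone | CC(=O)c1c(OCOC)cc(OC)cc1OCOC
F6 | step 2 | 1-[4-methoxy-2,6-bis(methoxymethoxy)phenyl]-5-methylhex-4-en-1-one | CC(C)=CCCC(=O)c1c(OCOC)cc(OC)cc1OCOC
F7 | step 2 | 1-(2,6-dihydroxy-4-methoxyphenyl)-5-methylhex-4-en-1-one | CC(C)=CCCC(=O)c1c(O)cc(OC)cc1O
F8 | step 3 | 2-hydroxy-7-methoxy-5-(methoxymethoxy)-3-(3-methylbut-2-enyl)chroman-4-one (mixture of diastereomers, racemic) | COCOc1cc(OC)cc2OC(O)C(CC=C(C)C)C(=O)c12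
F9 | step 6 | 2-[2,4-bis[(E)-prop-1-enoxy]phenyl]-5-hydroxy-7-methoxy-3-(3-methylbut-2-enyl)chromen-4-one | COc1cc(O)c2c(=O)c(CC=C(C)C)c(-c3ccc(O/C=C/C)cc3O/C=C/C)oc2c1
A1 | alternative 1 | methyl 3-[2,4-bis(methoxymethoxy)phenyl]-2-(3-methylbut-2-enyl)-3-oxopropanoate (racemic) | COC(=O)C(CC=C(C)C)C(=O)c1ccc(OCOC)cc1OCOC
A2 | alternative 1 | 5-methoxy-3-(methoxymethoxy)-2-(trimethylsilyl)phenyl trifluoromethanesulfonate | COCOc1cc(OC)cc(OS(=O)(=O)C(F)(F)F)c1[Si](C)(C)C
A3 | alternative 1 | 2-[2,4-bis(methoxymethoxy)phenyl]-7-methoxy-5-(methoxymethoxy)-3-(3-methylbut-2-enyl)chromen-4-one | COCOc1cc(OC)cc2oc(-c3ccc(OCOC)cc3OCOC)c(CC=C(C)C)c(=O)c12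
A4 | alternative 2 | methyl 4-[6-[2,4-bis(methoxymethoxy)phenyl]-5-(3-methylbut-2-enyl)-4-oxopyran-2-yl]-3-oxobutanoate | COC(=O)CC(=O)Cc1cc(=O)c(CC=C(C)C)c(-c2ccc(OCOC)cc2OCOC)o1
A5 | alternative 2 | 2-[2,4-bis(methoxymethoxy)phenyl]-5,7-dihydroxy-3-(3-methylbut-2-enyl)chromen-4-one | Oc1cc(O)c2c(=O)c(CC=C(C)C)c(-c3ccc(OCOC)cc3OCOC)oc2c1
A6 | alternative 3 | 2,6-dihydroxy-4-methoxybenzaldehyde | COc1cc(O)c(C=O)c(O)c1
A7 | alternative 3 | 2,4-bis(methoxymethoxy)-1-(5-methylhex-4-en-1-ynyl)benzene | COCOc1ccc(C#CCC=C(C)C)c(OCOC)c1
A8 | alternative 3 | 2-[2,4-bis(methoxymethoxy)phenyl]-5-hydroxy-7-methoxy-3-(3-methylbut-2-enyl)chromen-4-one | COc1cc(O)c2c(=O)c(CC=C(C)C)c(-c3ccc(OCOC)cc3OCOC)oc2c1
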